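The amounts come first: 19 mM of G against 34.2 mM of E, with 0.19 mM of D to feed the chain.

G 19 mM; E 34.2 mM; D 0.19 mM; time 8.0 min

    2 X → X2 (k1 = 6 × 10⁶ L mol⁻¹ s⁻¹)
    D → 2 X (k2 = 0.0100 s⁻¹)
    G + X ⇌ G.X (K3 = 2.8 × 10⁶ L mol⁻¹, k3 = 1.81 × 10⁵ L mol⁻¹ s⁻¹)
    L ⇌ J (K4 = 0.759, k4 = 0.363 s⁻¹)
    E + G.X → L + X (k5 = 63700 L mol⁻¹ s⁻¹)

- which holds at 8.0 min: what has brought the reaction to rest, or that it has not come to rest (all of G has reacted / it is still moving / forward and back rates have come level / E has run out first)
- L at 8.0 min, in percent of the G charged
- J at 8.0 min, in percent of the G charged

- a step written with two of one species runs at k times the square of its concentration and takes two of it each time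
- the reaction counts as stopped when no species that holds the G changes by six tenths of a point or more over the second half of the time
- run time (flask): 8.0 min

Each turn of the chain takes one G and one E, so E can cover G, with 15.2 mM to spare; G is the limiting reagent. Now we ask which constants must be known well. Write ki for the constant of D's breakdown, kt for the loss of X, ka for G taking up X, and K for the balance of J over L. With making and loss of X level,

[X] = √(ki[D]/kt) = 5.63 × 10⁻⁴ mM, and G lasts 1/(ka[X]) = 9.82 s.

As D fades, [X] fades with its root, so over the time t the run offers (2ka[X]/ki)(1 − exp(−ki t/2)) = 18.5 such lifetimes, with [X] taken at its starting value. Making kt 4 times larger lowers [X] by a factor 2 and still leaves 0.00950% of G, so the rate constants hardly touch the answer. G.X goes on with E at 2180 s⁻¹, faster than it falls back at 0.0646 s⁻¹. L and J relax with a half-life of 0.824 s, short against 8.0 min.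

K is different. The symmetric case, K = 1, gives L 50.0%; doubling our K gives 39.7%, and halving it gives 72.5%. So K is the number to know, and it is 0.759:

s = 1/(1 + K) = 56.9%

We call s the L share: the fraction of the product standing as L once L and J have balanced. We commit to L at s and J at 43.1%, with G reacted.

The forecast says all of G has reacted, with L at 56.9% and J at 43.1%, its ground for the split being that “L ⇌ J relaxes in seconds”. The simulation gives all of G has reacted, with L at 56.9% and J at 43.1%.

In this flask G stands at 0% and E at 44% after 8.00 min, so the L share 56.9% applies to the whole charge of G. The neighbouring flask has 14 mM of E, less than the 19 mM of G, so E is now limiting and can carry 73.7% of G into product. The same share then gives L 41.9% and J 31.8%. That neighbouring flask ends with E at 0%, L at 41.9%, J at 31.8% and G at 24.6%.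

All constants were chosen freely.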